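**Plan**
Locants (target ring): C1 = CH bearing the 2‑methylpropanoyl group, C2 = C=O, C3 = C(OH)(prenyl), C4 = C=O, C5 = CH(prenyl), C6 = CH2, C7 = CH(prenyl), C8 = C(CH3)(4‑methylpent‑3‑enyl).
Cuts, in retrosynthetic order: C3–C4 by a 1,2 O→C acyl shift, then the lactone C4–O bond, then C1–C2 (Claisen acylation), then re‑formation of C1–C4 as a temporary cyclohexane, then C5–prenyl, C1–acyl together with C8–(4‑methylpent‑3‑enyl), and C8–CH3.
Enabling feature: the C3 hydroxyl oxygen lies between the C2 and C4 ketones of the cyclooctane (a 2‑hydroxy‑1,3‑dione), so C4 can be held on that oxygen as the carbonyl of a nine‑membered lactone while C2=O acidifies C3–H; the tether is the C3 oxygen itself and nothing has to be removed afterwards.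
Forward order: an organocatalytic annulation gives a cyclohexenone; this temporary six‑membered ring collects the C8, C1 and C5 substituents, is opened by retro‑Claisen cleavage, extended by C2–C3, closed to the nine‑membered lactone and contracted to the cyclooctane.
Stereochemistry: C7 from the prolinol‑ether catalyst; C8 by conjugate addition anti to the C7 prenyl group; C5 by axial alkylation anti to the C7 prenyl group; C3 from a planar enolate in the ring contraction (both C3 epimers converge; the face is set by ring conformation); C1 by equilibration.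

Key step: step 11

Assumption: C1 lies between two carbonyl groups and is configurationally labile; the natural 1R configuration is taken to be the more stable one and to be reached on work‑up.

**Step 1**
Reactants: 1 5‑methylhex‑4‑enal; 2 but‑3‑en‑2‑one
Product: 4 (R)‑4‑(3‑methylbut‑2‑en‑1‑yl)cyclohex‑2‑en‑1‑one, via keto aldehyde 3 (not isolated)
Conditions: (R)‑α,α‑diphenylprolinol methyl ether (5 mol %), ethyl 3,4‑dihydroxybenzoate (20 mol %), neat, 4 °C; then LiOH (10 mol %), i‑PrOH, rt
Reagents that add atoms: none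
Why: Enamine‑catalysed asymmetric Michael addition of the aldehyde to the enone followed by intramolecular aldol condensation (organocatalytic Robinson annulation) should give the 4‑substituted cyclohexenone; the diphenyl(methoxy)methyl group of the (R)‑catalyst shields one face of the E‑enamine and so sets the stereocentre (future C7) as R.

**Step 2**
Reactants: 4 (R)‑4‑(3‑methylbut‑2‑en‑1‑yl)cyclohex‑2‑en‑1‑one
Product: 5 trimethyl{[(3R,4R)‑3‑methyl‑4‑(3‑methylbut‑2‑en‑1‑yl)cyclohex‑1‑en‑1‑yl]oxy}silane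
Conditions: MeMgBr (1.3 equiv), CuBr·SMe2 (10 mol %), TMSCl (2 equiv), THF, −78 → −40 °C; Et3N, pentane, filtration
Reagents that add atoms: methylmagnesium bromide C[Mg]Br; chlorotrimethylsilane C[Si](C)(C)Cl
Why: Copper‑catalysed conjugate addition of the Grignard reagent with in‑situ silyl trapping should give the regiodefined enol ether, the methyl group entering anti to the 4‑prenyl group (this centre is erased in step 3).

**Step 3**
Reactants: 5 trimethyl{[(3R,4R)‑3‑methyl‑4‑(3‑methylbut‑2‑en‑1‑yl)cyclohex‑1‑en‑1‑yl]oxy}silane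
Product: 6 (R)‑3‑methyl‑4‑(3‑methylbut‑2‑en‑1‑yl)cyclohex‑2‑en‑1‑one
Conditions: Pd(OAc)2 (1.05 equiv), MeCN, rt
Reagents that add atoms: none
Why: Saegusa–Ito oxidation: transfer of the enolate to divalent palladium and β‑hydride elimination toward the methyl‑bearing carbon should return the enone with the methyl group now on the β‑carbon, the γ‑stereocentre being untouched.

**Step 4**
Reactants: 6 (R)‑3‑methyl‑4‑(3‑methylbut‑2‑en‑1‑yl)cyclohex‑2‑en‑1‑one; 7 5‑bromo‑2‑methylpent‑2‑ene; 8 2‑methylpropanal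
Product: 10 (3R,4R)‑2‑(1‑hydroxy‑2‑methylpropyl)‑3‑methyl‑3‑(4‑methylpent‑3‑en‑1‑yl)‑4‑(3‑methylbut‑2‑en‑1‑yl)cyclohexan‑1‑one (diastereomer mixture at C2 and the carbinol carbon), via bromomagnesium enolate 9 (not isolated)
Conditions: 7, Mg, THF, rt; CuBr·SMe2 (20 mol %), 6, THF, −40 → −10 °C; then 8, −78 °C; sat. aq. NH4Cl
Reagents that add atoms: none
Why: Copper‑catalysed 1,4‑addition creates the quaternary C8 with the incoming chain anti to the neighbouring prenyl group (trans, as in the target), and the regiodefined magnesium enolate is intercepted at C1 in an aldol addition; the two further new centres are left uncontrolled because one becomes a ketone in step 5 and C1 is equilibrated at the end.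

**Step 5**
Reactants: 10 aldol adduct
Product: 11 (3R,4R)‑3‑methyl‑3‑(4‑methylpent‑3‑en‑1‑yl)‑4‑(3‑methylbut‑2‑en‑1‑yl)‑2‑(2‑methylpropanoyl)cyclohexan‑1‑one (drawn as the ring enol)
Conditions: Dess–Martin periodinane (1.3 equiv), CH2Cl2, 0 °C → rt
Reagents that add atoms: none
Why: Dess–Martin oxidation of a β‑hydroxy ketone to the 1,3‑diketone, with a reagent that leaves the trisubstituted alkenes alone.

**Step 6**
Reactants: 11 2‑acylcyclohexanone; 12 1‑bromo‑3‑methylbut‑2‑ene
Product: 14 (3R,4S,6S)‑3‑methyl‑3‑(4‑methylpent‑3‑en‑1‑yl)‑4,6‑bis(3‑methylbut‑2‑en‑1‑yl)‑2‑(2‑methylpropanoyl)cyclohexan‑1‑one (drawn as the ring enol), via dilithium dianion 13 (not isolated)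
Conditions: LiN(i‑Pr)2 (2.3 equiv), THF, −78 → 0 °C; then 12 (1.2 equiv), −78 → −20 °C; cold 1 M HCl
Reagents that add atoms: none
Why: γ‑Alkylation of a 1,3‑diketone dianion: the second deprotonation should occur at the ring CH2 (C5) in preference to the isopropyl methine, and the allylic bromide should enter axially on the face anti to the C7 prenyl group, giving the 5,7‑trans relationship (5S).

**Step 7**
Reactants: 14 prenylated 2‑acylcyclohexanone
Product: 15 (2S,4S,5S)‑5,9‑dimethyl‑5‑(3‑methyl‑2‑oxobutyl)‑2,4‑bis(3‑methylbut‑2‑en‑1‑yl)dec‑8‑enoic acid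
Conditions: KOH (5 equiv), EtOH–H2O, 70 °C; then 1 M HCl to pH 3
Reagents that add atoms: potassium hydroxide [K+].[OH-]
Why: Retro‑Claisen cleavage of a 2‑acylcyclohexanone: hydroxide should add to the ring carbonyl (C4), the more electrophilic of the two ketones, and the C4–C1 bond breaks with expulsion of the ketone enolate, which opens the temporary ring; C5 is then α to a carboxylate and is not epimerised.

**Step 8**
Reactants: 16 2,2‑dimethyl‑1,3‑dioxolan‑4‑one; 12 1‑bromo‑3‑methylbut‑2‑ene
Product: 18 (±)‑2,2‑dimethyl‑5‑(3‑methylbut‑2‑en‑1‑yl)‑1,3‑dioxolan‑4‑one, via lithium enolate 17 (not isolated)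
Conditions: LiN(SiMe3)2 (1.1 equiv) added to 16 and 12 (1.2 equiv), THF, −78 → −40 °C
Reagents that add atoms: none
Why: Enolate alkylation of the glycolic acid acetonide with an allylic bromide, the base being added to both partners to suppress self‑condensation; the product is racemic, which is of no consequence because C3 is planarised in step 11.

**Step 9**
Reactants: 15 keto acid; 18 prenylated dioxolanone
Product: 20 (2S,4S,5R)‑5‑[3‑hydroxy‑6‑methyl‑1‑(2‑methylpropanoyl)‑2‑oxohept‑5‑en‑1‑yl]‑5,9‑dimethyl‑2,4‑bis(3‑methylbut‑2‑en‑1‑yl)dec‑8‑enoic acid (epimer mixture at C1 and C3 of the target numbering), via dilithium enolate carboxylate 19 (not isolated)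
Conditions: LiN(i‑Pr)2 (2.2 equiv), THF, −78 °C; then 18 (1.3 equiv), −78 → −20 °C; cold 0.5 M HCl to pH 4
Reagents that add atoms: none
Why: Claisen‑type C‑acylation of the kinetic ketone enolate (formed on the CH2 side, C1) by the dioxolanone, whose tetrahedral adduct collapses with loss of acetone and frees the C3 hydroxyl directly; the lithium carboxylate keeps C4 inert toward Dieckmann re‑closure and C5 is not deprotonated at this temperature.

**Step 10**
Reactants: 20 seco acid
Product: 22 (3S,5S,6R)‑6‑methyl‑3,5,9‑tris(3‑methylbut‑2‑en‑1‑yl)‑6‑(4‑methylpent‑3‑en‑1‑yl)‑7‑(2‑methylpropanoyl)oxonane‑2,8‑dione (epimer mixture at C7 and C9 of the lactone), via mixed anhydride 21 (not isolated)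
Conditions: 2‑methyl‑6‑nitrobenzoic anhydride (MNBA, 1.3 equiv), DMAP (3 equiv), CH2Cl2, slow addition of 20 (final 2 mM), rt
Reagents that add atoms: none
Why: Shiina macrolactonization: the mixed anhydride is converted by DMAP into an acylpyridinium ion that is captured by the C3 hydroxyl under high dilution, the quaternary C8 and the three branch points favouring the medium‑ring closure; the configuration at C3 and C1 is irrelevant here.

**Step 11**
Reactants: 22 nine‑membered keto lactone
Product: 25 hyphenrone F, via dilithium dienolate 23 (not isolated), via oxiranyl alkoxide 24 (not isolated)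
Conditions: LiN(i‑Pr)2 (2.5 equiv), THF, −78 → −30 °C; AcOH, −78 °C
Reagents that add atoms: none
Why: Proposed new method: the base removes C1–H and then C3–H (α to the C2 ketone and to the lactone oxygen) to give a planar enolate at C3, whose carbon attacks the lactone carbonyl C4 hanging from its own oxygen to form an oxiranyl alkoxide; collapse of that alkoxide with cleavage of the C4–O bond completes a 1,2 O→C acyl shift, so the nine‑membered lactone contracts to the eight‑membered carbocycle with the C3 alkoxide and both flanking ketones at the final oxidation level (a mono‑enolate at C3 would react in the same way). The closest known reaction type is the Chan rearrangement of acyclic α‑acyloxy esters and ketones to α‑hydroxy‑β‑dicarbonyl compounds and its ring‑contracting use on a cyclic carbonate; new here is its use as a transannular contraction of a medium‑ring keto lactone to a carbocycle. The cyclooctane is closed through a 3‑exo‑trig attack inside the existing ring, which replaces a direct eight‑membered C–C closure by a first‑order 1,2‑shift. The new C3 stereocentre comes from the planar enolate, so both C3 epimers of 22 converge; the face is fixed by the conformation of the cis‑enolate ring, in which the quaternary C8 and the C5 and C7 prenyl groups decide on which side the C4 carbonyl lies, and the 3R product (hydroxyl cis to the C8 methyl) is expected from the conformer that keeps the C8 4‑methylpent‑3‑enyl chain and the C5 prenyl group outside the ring, although this is the least secure prediction of the route. The step needs deprotonation at C3 and not at C5 (α to the lactone), which the higher acidity of the α‑acyloxy ketone position should secure, and C‑attack at C3 and not at the more hindered C2; C1 is re‑protonated to the more stable 1R epimer on work‑up.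

**Compound list**
1 | 5‑methylhex‑4‑enal | CC(C)=CCCC=O | starting material
2 | but‑3‑en‑2‑one | CC(=O)C=C | starting material
3 | (R)‑2‑(3‑methylbut‑2‑en‑1‑yl)‑5‑oxohexanal (not isolated) | O=C[C@@H](CC=C(C)C)CCC(C)=O | intermediate
4 | (R)‑4‑(3‑methylbut‑2‑en‑1‑yl)cyclohex‑2‑en‑1‑one | O=C1C=C[C@@H](CC=C(C)C)CC1 | intermediate
5 | trimethyl{[(3R,4R)‑3‑methyl‑4‑(3‑methylbut‑2‑en‑1‑yl)cyclohex‑1‑en‑1‑yl]oxy}silane | C[Si](C)(C)OC1=C[C@H](C)[C@@H](CC=C(C)C)CC1 | intermediate
6 | (R)‑3‑methyl‑4‑(3‑methylbut‑2‑en‑1‑yl)cyclohex‑2‑en‑1‑one | O=C1C=C(C)[C@@H](CC=C(C)C)CC1 | intermediate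
7 | 5‑bromo‑2‑methylpent‑2‑ene | CC(C)=CCCBr | starting material
8 | 2‑methylpropanal | CC(C)C=O | starting material
9 | bromomagnesium (3R,4R)‑3‑methyl‑3‑(4‑methylpent‑3‑en‑1‑yl)‑4‑(3‑methylbut‑2‑en‑1‑yl)cyclohex‑1‑en‑1‑olate (not isolated) | CC(C)=CCC[C@]1(C)[C@@H](CC=C(C)C)CCC(O[Mg]Br)=C1 | intermediate
10 | (3R,4R)‑2‑(1‑hydroxy‑2‑methylpropyl)‑3‑methyl‑3‑(4‑methylpent‑3‑en‑1‑yl)‑4‑(3‑methylbut‑2‑en‑1‑yl)cyclohexan‑1‑one, diastereomer mixture | CC(C)=CCC[C@]1(C)[C@@H](CC=C(C)C)CCC(=O)C1C(O)C(C)C | intermediate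
11 | (3R,4R)‑3‑methyl‑3‑(4‑methylpent‑3‑en‑1‑yl)‑4‑(3‑methylbut‑2‑en‑1‑yl)‑2‑(2‑methylpropanoyl)cyclohexan‑1‑one, ring enol drawn | CC(C)=CCC[C@]1(C)[C@@H](CC=C(C)C)CCC(O)=C1C(=O)C(C)C | intermediate
12 | 1‑bromo‑3‑methylbut‑2‑ene | CC(C)=CCBr | starting material
13 | dilithium dianion of 11, enolates at the exocyclic carbonyl and at ring C4=C5 (not isolated) | [Li+].[Li+].CC(C)=CCC[C@]1(C)[C@@H](CC=C(C)C)CC=C([O-])C1=C([O-])C(C)C | intermediate
14 | (3R,4S,6S)‑3‑methyl‑3‑(4‑methylpent‑3‑en‑1‑yl)‑4,6‑bis(3‑methylbut‑2‑en‑1‑yl)‑2‑(2‑methylpropanoyl)cyclohexan‑1‑one, ring enol drawn | CC(C)=CCC[C@]1(C)[C@@H](CC=C(C)C)C[C@H](CC=C(C)C)C(O)=C1C(=O)C(C)C | intermediate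
15 | (2S,4S,5S)‑5,9‑dimethyl‑5‑(3‑methyl‑2‑oxobutyl)‑2,4‑bis(3‑methylbut‑2‑en‑1‑yl)dec‑8‑enoic acid | CC(C)=CCC[C@](CC(=O)C(C)C)(C)[C@@H](CC=C(C)C)C[C@H](CC=C(C)C)C(=O)O | intermediate
16 | 2,2‑dimethyl‑1,3‑dioxolan‑4‑one | CC1(C)OCC(=O)O1 | starting material
17 | lithium enolate of 16 (not isolated) | [Li+].CC1(C)OC=C([O-])O1 | intermediate
18 | (±)‑2,2‑dimethyl‑5‑(3‑methylbut‑2‑en‑1‑yl)‑1,3‑dioxolan‑4‑one | CC(C)=CCC1OC(C)(C)OC1=O | intermediate
19 | dilithium salt of 15, lithium carboxylate and lithium enolate at C1 (not isolated) | [Li+].[Li+].CC(C)=CCC[C@](C=C([O-])C(C)C)(C)[C@@H](CC=C(C)C)C[C@H](CC=C(C)C)C(=O)[O-] | intermediate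
20 | (2S,4S,5R)‑5‑[3‑hydroxy‑6‑methyl‑1‑(2‑methylpropanoyl)‑2‑oxohept‑5‑en‑1‑yl]‑5,9‑dimethyl‑2,4‑bis(3‑methylbut‑2‑en‑1‑yl)dec‑8‑enoic acid, epimer mixture at the two side‑chain centres | CC(C)=CCC[C@](C(C(=O)C(C)C)C(=O)C(O)CC=C(C)C)(C)[C@@H](CC=C(C)C)C[C@H](CC=C(C)C)C(=O)O | intermediate
21 | mixed anhydride of 20 with 2‑methyl‑6‑nitrobenzoic acid (not isolated) | CC(C)=CCC[C@](C(C(=O)C(C)C)C(=O)C(O)CC=C(C)C)(C)[C@@H](CC=C(C)C)C[C@H](CC=C(C)C)C(=O)OC(=O)c1c(C)cccc1[N+](=O)[O-] | intermediate
22 | (3S,5S,6R)‑6‑methyl‑3,5,9‑tris(3‑methylbut‑2‑en‑1‑yl)‑6‑(4‑methylpent‑3‑en‑1‑yl)‑7‑(2‑methylpropanoyl)oxonane‑2,8‑dione, epimer mixture at C7 and C9 | CC(C)=CCC[C@]1(C)[C@@H](CC=C(C)C)C[C@H](CC=C(C)C)C(=O)OC(CC=C(C)C)C(=O)C1C(=O)C(C)C | intermediate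
23 | dilithium dienolate of 22, C1 and C3 deprotonated (not isolated) | [Li+].[Li+].CC(C)=CCC[C@]1(C)[C@@H](CC=C(C)C)C[C@H](CC=C(C)C)C(=O)OC(CC=C(C)C)=C([O-])C1=C([O-])C(C)C | intermediate
24 | oxiranyl alkoxide: oxirane spanning C3 and C4 on the eight‑membered carbocycle, alkoxide on C4 (configuration at C4 not defined), C1 still an enolate (not isolated) | [Li+].[Li+].CC(C)=CCC[C@]1(C)[C@@H](CC=C(C)C)C[C@H](CC=C(C)C)C2([O-])O[C@@]2(CC=C(C)C)C(=O)C1=C([O-])C(C)C | intermediate
25 | hyphenrone F, (2R,4R,5R,6S,8S)‑2‑hydroxy‑5‑methyl‑2,6,8‑tris(3‑methylbut‑2‑en‑1‑yl)‑5‑(4‑methylpent‑3‑en‑1‑yl)‑4‑(2‑methylpropanoyl)cyclooctane‑1,3‑dione | CC(C)=CCC[C@]1(C)[C@@H](CC=C(C)C)C[C@H](CC=C(C)C)C(=O)[C@](O)(CC=C(C)C)C(=O)[C@H]1C(=O)C(C)C | target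

**Totals**
Total steps: 11. Longest linear sequence: 10 (steps 1–7 and 9–11).

**Steps most likely to fail**

Step 11 (proposed new method). What may go wrong: attack of the enolate on the undesired face of C3; migration of the acyl group between the two oxygen atoms of the enediolate before the shift, which would deliver C4 to C2; deprotonation at C5 with loss of configuration. The fallback uses known chemistry (enolate C‑acylation, Claisen ring closure, enolate hydroxylation with an N‑sulfonyloxaziridine), sets out from 15 and returns to the route at 25. 5‑Methylhex‑4‑enoic acid is converted with carbonyldiimidazole into 1‑(5‑methylhex‑4‑enoyl)imidazole F1. The dilithio derivative of 15, made as in step 9, is acylated with F1 to give the 1,3‑diketo acid F2, and TMSCHN2 gives the methyl ester F3. LiN(i‑Pr)2 (3 equiv) under high dilution should then close the ring by Claisen condensation of the diketone dianion (C3) onto the C4 ester, the product 3‑deoxyhyphenrone F F4 being held as a stabilised polyanion. C3, now flanked by two ring ketones, is hydroxylated through its potassium enolate (KN(SiMe3)2) with (camphorsulfonyl)oxaziridine, the enantiomer of the reagent being chosen to reinforce the desired face, to give 25.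

Step 10. What may go wrong: intermolecular esterification to oligomers, O‑acylation of the 1,3‑diketone enol by the activated acid, or cyclodehydration of the α′‑hydroxy‑1,3‑diketone to a furanone. The fallback sets out from 20 and returns at 25 without passing through the lactone. TMSCHN2 gives the methyl ester F5, and TESOTf with 2,6‑lutidine gives the silyl ether F6. LiN(i‑Pr)2 (2.5 equiv) should then close the same C3–C4 bond by direct Claisen condensation of the C3 carbanion of the diketone dianion onto the ester, giving O‑triethylsilyl hyphenrone F F7, and HF·pyridine removes the silyl group to give 25.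

Step 9. What may go wrong: proton transfer from the dioxolanone to the hindered enolate, O‑acylation, or enolisation toward the isopropyl group. The fallback replaces the acylation by an aldol addition and an oxidation; it sets out from 15 (with 18) and returns at 20. K2CO3 in MeOH opens 18 to methyl 2‑hydroxy‑5‑methylhex‑4‑enoate F8, TESCl with imidazole gives methyl 5‑methyl‑2‑(triethylsilyloxy)hex‑4‑enoate F9, and i‑Bu2AlH at −78 °C gives 5‑methyl‑2‑(triethylsilyloxy)hex‑4‑enal F10. The dilithio derivative of 15 adds to F10 to give the aldol adduct F11, Dess–Martin oxidation gives the silyl‑protected diketo acid F12, and HF·pyridine returns 20.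

**Further compounds**
F1 | step 11 | 1‑(5‑methylhex‑4‑enoyl)‑1H‑imidazole | CC(C)=CCCC(=O)n1ccnc1
F2 | step 11 | (2S,4S,5R)‑5,9‑dimethyl‑5‑[6‑methyl‑1‑(2‑methylpropanoyl)‑2‑oxohept‑5‑en‑1‑yl]‑2,4‑bis(3‑methylbut‑2‑en‑1‑yl)dec‑8‑enoic acid | CC(C)=CCC[C@](C(C(=O)C(C)C)C(=O)CCC=C(C)C)(C)[C@@H](CC=C(C)C)C[C@H](CC=C(C)C)C(=O)O
F3 | step 11 | methyl ester of F2 | CC(C)=CCC[C@](C(C(=O)C(C)C)C(=O)CCC=C(C)C)(C)[C@@H](CC=C(C)C)C[C@H](CC=C(C)C)C(=O)OC
F4 | step 11 | 3‑deoxyhyphenrone F (C3–H in place of C3–OH; C1 and C3 enolisable) | CC(C)=CCC[C@]1(C)[C@@H](CC=C(C)C)C[C@H](CC=C(C)C)C(=O)C(CC=C(C)C)C(=O)C1C(=O)C(C)C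
F5 | step 10 | methyl ester of 20 | CC(C)=CCC[C@](C(C(=O)C(C)C)C(=O)C(O)CC=C(C)C)(C)[C@@H](CC=C(C)C)C[C@H](CC=C(C)C)C(=O)OC
F6 | step 10 | triethylsilyl ether of F5 | CC(C)=CCC[C@](C(C(=O)C(C)C)C(=O)C(O[Si](CC)(CC)CC)CC=C(C)C)(C)[C@@H](CC=C(C)C)C[C@H](CC=C(C)C)C(=O)OC
F7 | step 10 | O‑triethylsilyl hyphenrone F | CC(C)=CCC[C@]1(C)[C@@H](CC=C(C)C)C[C@H](CC=C(C)C)C(=O)[C@](O[Si](CC)(CC)CC)(CC=C(C)C)C(=O)[C@H]1C(=O)C(C)C
F8 | step 9 | methyl 2‑hydroxy‑5‑methylhex‑4‑enoate | COC(=O)C(O)CC=C(C)C
F9 | step 9 | methyl 5‑methyl‑2‑(triethylsilyloxy)hex‑4‑enoate | COC(=O)C(O[Si](CC)(CC)CC)CC=C(C)C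
F10 | step 9 | 5‑methyl‑2‑(triethylsilyloxy)hex‑4‑enal | O=CC(O[Si](CC)(CC)CC)CC=C(C)C
F11 | step 9 | aldol adduct of 15 with F10 (β‑hydroxy ketone acid, diastereomer mixture) | CC(C)=CCC[C@](C(C(=O)C(C)C)C(O)C(O[Si](CC)(CC)CC)CC=C(C)C)(C)[C@@H](CC=C(C)C)C[C@H](CC=C(C)C)C(=O)O
F12 | step 9 | triethylsilyl ether of 20 | CC(C)=CCC[C@](C(C(=O)C(C)C)C(=O)C(O[Si](CC)(CC)CC)CC=C(C)C)(C)[C@@H](CC=C(C)C)C[C@H](CC=C(C)C)C(=O)O
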